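**Retrosynthetic overview**
- Target ⇐ mono-oxidation of one of the two homotopic allylic carbinols of the C2-symmetric (3R,6S,3'R,6'S)-ε,ε-carotene-3,3'-diol.
- Diol ⇐ two-fold Wittig reaction, C15 + C10 + C15: two identical hydroxy C15 phosphonium salts and the C10 trienedial.
- C15 salt ⇐ catalyst-controlled ketone reduction and phosphonium formation from a (6S)-3-oxo-ε C15 dienol. Its C6 stereocentre comes from an amine-catalysed enantioselective 1,3-proton shift of the achiral 3-oxo-β isomer (the new step).
- Achiral 3-oxo-β dienol ⇐ base-free Stille coupling of a ketoisophorone-derived enol triflate with a C5 dienylstannane.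
- No ring is formed in the route: both cyclohexene rings come intact from ketoisophorone, the single ring precursor, which is used twice.

Assumption: the cinchona-derived amine is used as the pseudoenantiomer that delivers the (6S) enone, and catalyst-bound species of catalytic cycles are described in the Why lines and carry no number.

**Step 1**
Reactants: 1 ketoisophorone (2,6,6-trimethylcyclohex-2-ene-1,4-dione)
Product: 3 enol triflate 2,6,6-trimethyl-4-oxocyclohex-1-en-1-yl trifluoromethanesulfonate, via lithium enolate 2 (not isolated)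
Conditions: LiBH(s-Bu)3 (1.0 equiv), THF, −78 °C, 30 min; then Comins' reagent (1.1 equiv), −78 to 0 °C; water work-up, neutral silica
Reagents that add atoms: Comins' reagent, N-(5-chloropyridin-2-yl)bis(trifluoromethanesulfonimide), Clc1ccc(nc1)N(S(=O)(=O)C(F)(F)F)S(=O)(=O)C(F)(F)F
Why: Conjugate hydride reduction with enolate trapping (reductive triflation): the bulky hydride adds to the unsubstituted alkene carbon of the doubly activated enedione and gives regiospecifically the tetrasubstituted enolate 2, which the pyridyl triflimide O-sulfonylates; no stereocentre is formed and every species stays achiral.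

**Step 2**
Reactants: 4 (E)-3-methylpent-2-en-4-yn-1-ol
Product: 5 (2E,4E)-3-methyl-5-(tributylstannyl)penta-2,4-dien-1-ol
Conditions: Bu3SnH (1.1 equiv), PdCl2(PPh3)2 (2 mol %), THF, 0 °C; chromatography
Reagents that add atoms: tributyltin hydride, CCCC[SnH](CCCC)CCCC
Why: Palladium-catalysed syn-hydrostannation of a terminal alkyne puts tin on the terminal carbon and H cis to it, giving the (E)-vinylstannane; the minor internal regioisomer is removed by chromatography.

**Step 3**
Reactants: 3 enol triflate; 5 dienylstannane
Product: 6 (2E,4E)-3-methyl-5-(2,6,6-trimethyl-4-oxocyclohex-1-en-1-yl)penta-2,4-dien-1-ol (achiral 3-oxo-β C15 dienol)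
Conditions: Pd2(dba)3 (2.5 mol %), AsPh3 (20 mol %), NMP, 50 °C; aq. KF work-up, filtration through neutral alumina, used at once
Reagents that add atoms: none
Why: Stille cross-coupling with retention of both alkene geometries; zerovalent palladium with the weak donor AsPh3 speeds transmetalation for the hindered tetrasubstituted triflate, and because no base is present the β,γ-unsaturated ketone does not drift into conjugation.

**Step 4**
Reactants: 6 achiral 3-oxo-β C15 dienol
Product: 7 (2E,4E)-3-methyl-5-[(1S)-2,6,6-trimethyl-4-oxocyclohex-2-en-1-yl]penta-2,4-dien-1-ol ((6S)-3-oxo-ε C15 dienol)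
Conditions: 9-amino-9-deoxy-epi-quinine or 9-amino-9-deoxy-epi-quinidine (10 mol %, with the pseudoenantiomer chosen for (S)-7), 4-nitrobenzoic acid (20 mol %), toluene, 0 °C, 24–48 h; stopped at full conversion
Reagents that add atoms: none
Why: Proposed new method: the primary amine condenses with the unconjugated ring ketone, the quinuclidine nitrogen removes the α proton (C4) to give an extended dienamine, and the resulting quinuclidinium returns that proton suprafacially to one enantiotopic face of the γ carbon (C6), which it can reach while the remote chain positions lie outside its span; hydrolysis releases the conjugated enone, estimated about 2 kcal/mol more stable (compare isophorone with its β,γ isomer) and slow to re-enter the cycle, so C6 is set as (S) in the first stereocentre-forming event of the route; the closest known reaction type is the amine-catalysed enantioselective isomerisation of simple 4-substituted cyclohex-3-enones to cyclohex-2-enones by iminium/dienamine proton transfer, not yet shown for a tetrasubstituted alkene whose protonated carbon carries a dienyl group and sits next to a quaternary carbon.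

**Step 5**
Reactants: 7 (6S)-3-oxo-ε C15 dienol
Product: 8 (2E,4E)-5-[(1S,4R)-4-hydroxy-2,6,6-trimethylcyclohex-2-en-1-yl]-3-methylpenta-2,4-dien-1-ol
Conditions: (S)-2-methyl-CBS-oxazaborolidine (20 mol %), catecholborane (2.5 equiv), toluene, −78 °C; MeOH quench, aq. NaHCO3 work-up
Reagents that add atoms: none
Why: Corey–Bakshi–Shibata reduction under catalyst control: with the alkenyl arm of the enone as the large group the (S)-oxazaborolidine delivers hydride to give the (3R) carbinol, cis to the side chain, overriding the weak substrate bias that favours the trans alcohol with uncatalysed bulky hydrides; catecholborane at −78 °C leaves the diene alone.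

**Step 6**
Reactants: 8 (3R,6S) C15 diol
Product: 9 [(2E,4E)-5-[(1S,4R)-4-hydroxy-2,6,6-trimethylcyclohex-2-en-1-yl]-3-methylpenta-2,4-dien-1-yl]triphenylphosphonium bromide
Conditions: PPh3·HBr (1.05 equiv), MeOH, 0 °C to rt, 12 h; crystallisation (EtOAc/CH2Cl2)
Reagents that add atoms: triphenylphosphine hydrobromide, [Br-].c1ccc(cc1)[PH+](c1ccccc1)c1ccccc1
Why: SN1-type allylic substitution (standard C15 Wittig-salt formation): the primary dienylic alcohol ionises to a methyl-stabilised pentadienyl cation far more readily than the ring allylic alcohol, so C3 and C6 are untouched, and the all-E salt crystallises, which also upgrades purity.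

**Step 7**
Reactants: 9 C15 phosphonium bromide (2.1 equiv); 10 (2E,4E,6E)-2,7-dimethylocta-2,4,6-trienedial (1.0 equiv)
Product: 13 all-E (3R,6S,3'R,6'S)-ε,ε-carotene-3,3'-diol, via phosphorus ylide 11 (not isolated), via C25 hydroxy-apocarotenal 12 (not isolated)
Conditions: NaOMe (2.2 equiv), MeOH/CH2Cl2, 0 °C to rt, 3 h; then reflux in n-heptane/EtOH under argon in the dark (Z to E); crystallisation (CH2Cl2/MeOH)
Reagents that add atoms: none
Why: Two-fold Wittig olefination: ylide 11 condenses with the dial to 12 and a second ylide with 12; the Z isomers at the two new 11,12 double bonds isomerise thermally to all-E; no stereocentre is formed, and the dimerisation raises enantiomeric purity because the minor C15 enantiomer ends up mainly in a separable diastereomer.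

**Step 8**
Reactants: 13 C2-symmetric C40 diol
Product: 14 all-E (6S,3'R,6'S)-3'-hydroxy-ε,ε-caroten-3-one (CNP0344065.5)
Conditions: activated MnO2 (about 10 wt equiv), acetone, rt, dark, argon, HPLC control, stopped near half conversion; chromatography, recovered 13 recycled
Reagents that add atoms: none
Why: MnO2 oxidation of an allylic alcohol: the two carbinols of 13 are homotopic, so oxidation of either gives the same compound 14 (statistical ceiling near 50 % per pass, with diol recycled and the dione separated); the neutral heterogeneous conditions leave the polyene, the remaining (3'R) carbinol and the base-sensitive C6–H of the new enone untouched.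

**Compound list**
1 | ketoisophorone (2,6,6-trimethylcyclohex-2-ene-1,4-dione) | CC1=CC(=O)CC(C)(C)C1=O | starting material
2 | lithium 2,6,6-trimethyl-4-oxocyclohex-1-en-1-olate | [Li+].[O-]C1=C(C)CC(=O)CC1(C)C | intermediate
3 | 2,6,6-trimethyl-4-oxocyclohex-1-en-1-yl trifluoromethanesulfonate | CC1=C(OS(=O)(=O)C(F)(F)F)C(C)(C)CC(=O)C1 | intermediate
4 | (E)-3-methylpent-2-en-4-yn-1-ol | C#C/C(C)=C/CO | starting material
5 | (2E,4E)-3-methyl-5-(tributylstannyl)penta-2,4-dien-1-ol | CCCC[Sn](CCCC)(CCCC)/C=C/C(C)=C/CO | intermediate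
6 | (2E,4E)-3-methyl-5-(2,6,6-trimethyl-4-oxocyclohex-1-en-1-yl)penta-2,4-dien-1-ol | CC1=C(/C=C/C(C)=C/CO)C(C)(C)CC(=O)C1 | intermediate
7 | (2E,4E)-3-methyl-5-[(1S)-2,6,6-trimethyl-4-oxocyclohex-2-en-1-yl]penta-2,4-dien-1-ol | CC1=CC(=O)CC(C)(C)[C@@H]1/C=C/C(C)=C/CO | intermediate
8 | (2E,4E)-5-[(1S,4R)-4-hydroxy-2,6,6-trimethylcyclohex-2-en-1-yl]-3-methylpenta-2,4-dien-1-ol | OC/C=C(C)/C=C/[C@@H]1C(C)=C[C@H](O)CC1(C)C | intermediate
9 | [(2E,4E)-5-[(1S,4R)-4-hydroxy-2,6,6-trimethylcyclohex-2-en-1-yl]-3-methylpenta-2,4-dien-1-yl]triphenylphosphonium bromide | c1ccccc1[P+](c1ccccc1)(c1ccccc1)C/C=C(C)/C=C/[C@@H]1C(C)=C[C@H](O)CC1(C)C.[Br-] | intermediate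
10 | (2E,4E,6E)-2,7-dimethylocta-2,4,6-trienedial | O=C/C(C)=C/C=C/C=C(C)/C=O | starting material
11 | triphenylphosphonium ylide of 9 (carbanion at the carbon next to phosphorus) | c1ccccc1[P+](c1ccccc1)(c1ccccc1)[CH-]/C=C(C)/C=C/[C@@H]1C(C)=C[C@H](O)CC1(C)C | intermediate
12 | (2E,4E,6E,8E,10E,12E)-13-[(1S,4R)-4-hydroxy-2,6,6-trimethylcyclohex-2-en-1-yl]-2,7,11-trimethyltrideca-2,4,6,8,10,12-hexaenal | O=C/C(C)=C/C=C/C=C(C)/C=C/C=C(C)/C=C/[C@@H]1C(C)=C[C@H](O)CC1(C)C | intermediate
13 | all-E (3R,6S,3'R,6'S)-ε,ε-carotene-3,3'-diol | CC1=C[C@H](O)CC(C)(C)[C@@H]1/C=C/C(C)=C/C=C/C(C)=C/C=C/C=C(C)/C=C/C=C(C)/C=C/[C@@H]1C(C)=C[C@H](O)CC1(C)C | intermediate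
14 | all-E (6S,3'R,6'S)-3'-hydroxy-ε,ε-caroten-3-one | CC1=CC(=O)CC(C)(C)[C@@H]1/C=C/C(C)=C/C=C/C(C)=C/C=C/C=C(C)/C=C/C=C(C)/C=C/[C@@H]1C(C)=C[C@H](O)CC1(C)C | target

**Step count**
Total: 8 steps. Longest linear sequence: 7 steps (steps 1, 3, 4, 5, 6, 7, 8 from ketoisophorone).

**Three steps most likely to fail**

Step 4 (the proposed new isomerisation). Possible failures are slow turnover at the hindered, fully substituted γ carbon, low enantioselectivity, proton return to a remote chain position, or acid-assisted ionisation of the dienylic alcohol. The fallback sets out from 6 and comes back at 7. DBU (5 mol %) in CH2Cl2 carries out the ordinary base-catalysed β,γ to α,β shift and gives racemic (2E,4E)-3-methyl-5-(2,6,6-trimethyl-4-oxocyclohex-2-en-1-yl)penta-2,4-dien-1-ol F1. Its enantiomers are separated by preparative chiral SFC; the (S) enantiomer is 7, and the (R) enantiomer is re-racemised with DBU and recycled.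

Step 1 (reductive triflation). The hydride may attack the unhindered C4 carbonyl in 1,2-fashion, or the enolate may scramble by proton transfer before it is trapped. The fallback sets out from 1 and comes back at 3. Zn dust in AcOH reduces the enedione double bond to racemic 2,2,6-trimethylcyclohexane-1,4-dione F2. Ethylene glycol with TsOH ketalises only the unhindered carbonyl to 7,7,9-trimethyl-1,4-dioxaspiro[4.5]decan-8-one F3. KN(SiMe3)2 followed by PhNTf2 enolises the one available position and gives the achiral 7,9,9-trimethyl-1,4-dioxaspiro[4.5]dec-7-en-8-yl trifluoromethanesulfonate F4, which erases the racemic centre. Brief hydrolysis with aqueous oxalic acid in THF then returns 3.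

Step 5 (cis-selective reduction). The neopentyl CH2 arm may be too similar in size to the alkenyl arm for good catalyst control, leaving a cis/trans mixture. The fallback sets out from 7 and comes back at 8. KBH(s-Bu)3 in THF at −78 °C attacks anti to the axial ring methyl and gives mainly the trans diol (2E,4E)-5-[(1S,4S)-4-hydroxy-2,6,6-trimethylcyclohex-2-en-1-yl]-3-methylpenta-2,4-dien-1-ol F5. A double Mitsunobu reaction (4-nitrobenzoic acid, PPh3, DIAD, THF, 0 °C) esterifies the primary alcohol and inverts the ring carbinol, giving (2E,4E)-5-[(1S,4R)-2,6,6-trimethyl-4-(4-nitrobenzoyloxy)cyclohex-2-en-1-yl]-3-methylpenta-2,4-dien-1-yl 4-nitrobenzoate F6. Methanolysis with K2CO3 in MeOH then gives 8.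

**Further compounds**
F1 | step 4 | racemic (2E,4E)-3-methyl-5-(2,6,6-trimethyl-4-oxocyclohex-2-en-1-yl)penta-2,4-dien-1-ol | CC1=CC(=O)CC(C)(C)C1/C=C/C(C)=C/CO
F2 | step 1 | racemic 2,2,6-trimethylcyclohexane-1,4-dione | CC1CC(=O)CC(C)(C)C1=O
F3 | step 1 | racemic 7,7,9-trimethyl-1,4-dioxaspiro[4.5]decan-8-one | CC1CC2(CC(C)(C)C1=O)OCCO2
F4 | step 1 | 7,9,9-trimethyl-1,4-dioxaspiro[4.5]dec-7-en-8-yl trifluoromethanesulfonate | CC1=C(OS(=O)(=O)C(F)(F)F)C(C)(C)CC2(C1)OCCO2
F5 | step 5 | (2E,4E)-5-[(1S,4S)-4-hydroxy-2,6,6-trimethylcyclohex-2-en-1-yl]-3-methylpenta-2,4-dien-1-ol | OC/C=C(C)/C=C/[C@@H]1C(C)=C[C@@H](O)CC1(C)C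
F6 | step 5 | (2E,4E)-5-[(1S,4R)-2,6,6-trimethyl-4-(4-nitrobenzoyloxy)cyclohex-2-en-1-yl]-3-methylpenta-2,4-dien-1-yl 4-nitrobenzoate | O=C(OC/C=C(C)/C=C/[C@@H]1C(C)=C[C@H](OC(=O)c2ccc(cc2)[N+](=O)[O-])CC1(C)C)c1ccc(cc1)[N+](=O)[O-]
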